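All runs were computed for substances that don't exist; noise was put on by code.

We decide first to hold the two earlier runs against each other, row by row, before choosing any rate law, because the concentration that would set the order, the charge of substrate, differs between them.

| flask | substrate | remark | time |
|---|---|---|---|
| Friday's | 0.55 M | run made earlier |  |
| Thursday's | 0.83 M | run made earlier |  |
| flask | 1.1 M |  | 6.0 min |

| run | time / min | target / % |
|---|---|---|
| Friday's | 0.167 | 22.5 |
| Friday's | 0.333 | 31.8 |
| Friday's | 1.33 | 12.8 |
| Friday's | 6.00 | 11.1 |
| Thursday's | 0.167 | 25.6 |
| Thursday's | 0.333 | 30.6 |
| Thursday's | 1.33 | 12.8 |
| Thursday's | 6.00 | 9.0 |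

(standard deviation of a reading: 1 percentage point)



1. the moment within 6.0 min at which there is most target
2. the amount of target, in percent of the substrate charged, at that time
3. the first time at which target reaches 21%, in the same percent, in min

Read down the tables, taking Friday's reading minus Thursday's. At 0.167 min the difference is −3.1 percentage points, at 0.333 min it is 1.2 points, at 1.33 min both runs read 12.8%, and at 6.00 min it is 2.1 points. The signs disagree. Their mean is 0.05 points; this charge shift, the mean over the rows of the lower charge's target minus the higher charge's, is what we carry.

With 1 point of scatter per reading, that mean has a standard deviation of 0.71 points, and the shift is smaller. Steps that are all first order give a percent curve that does not move with the charge, and the mean difference of these two runs is smaller than its scatter, although single rows differ by more. So we carry their mean curve unmoved to 1.1 M, beyond both charges. Our own reckoning is a peak near 0.333 min of 31.2%. A straight line from the origin through the mean 24.0% reaches 21% at 0.146 min.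

The forecast differs: 32% at 0.28 min, and 21% at 0.115 min, on the ground that “Formation therefore speeds up modestly with concentration”.

The flask gives 30.4% at 0.355 min, and 21% at 0.158 min.

    substrate → intermediate A (k = 0.470 s⁻¹)
    intermediate A → intermediate B (k = 0.0520 s⁻¹)
    intermediate B → target (k = 1.40 s⁻¹)
    2 substrate → self-condensation product (k = 0.0360 M⁻¹ s⁻¹)
    target ⇌ isomer of the product (K = 8.10, k = 0.0680 s⁻¹)

With a shift of 0.05 points we carried the curve unmoved to the flask, and the neighbour flask, with the same charge and read at 15 min, holds 10.2% after a highest 30.4%. Early in the flask, at 0.0233 min, target has a half-life of 0.17 min by the forward step to the isomer of the product, shorter than the 0.22 min of intermediate A on its path to intermediate B. At 0.355 min the flask holds 30.4% target beside 34.1% intermediate A.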